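**Plan**

1. Retrosynthetic cuts, in order: the C4–O–C7 hemiketal bridge (back to a Z-alkene flanked by C4–OH and C7–OH), the C8 urocanate, C9–C10, the lactone bond O12–C8, C3–C4 and C1–C2. The lactate-derived piece already carries C6 on C7.
2. Feature that allows the key step: with C8 as a ketone, C8(=O)–C9H2–C10H–C11=C12 (ring-fusion carbon C10 plus the cyclohexene alkene) is a γ,δ-unsaturated ketone. It is the product of a Claisen shift of the allyl vinyl ether C9=C8–O–C12–C11=C10, in which the cyclohexene carbon C12 carries the oxygen.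
3. Forward order: cyclohexene from (S)-carvone → chain joined at C3–C4 by an aldol reaction with the lactate-derived C4–C8 ynal → twelve-membered lactone (C8 acid onto O12) → 2-methylene oxacycle → ten-membered carbocycle by [3,3] ring contraction → dihydrofuran hemiketal last.
4. Stereochemistry: C14 from carvone; C1 by trans allylation; C12 by nucleophilic epoxidation and Wharton transposition; C10 by suprafacial transfer from C12; C3 by the oxazolidinone auxiliary; C7 from (R)-lactic acid by self-regeneration of the stereocentre; C8 by CBS reduction; C4 by the oxygen bridge.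

Key step: step 25

Numbering: eunicellane locants are used (C1/C10 ring fusion, C3 bearing C15, C4, C7, C8, C11=C12, C14 bearing isopropyl); C15 is the carbon on C3 that ends as the ester carbon.

Remark: C3 lies α to the ester and to the masked C4 ketone; it is assumed that this centre keeps the configuration set in step 17 under the neutral end-game conditions, as it does in the natural product itself.

**Route**

Step 1
Reactants: 1 (S)-(+)-carvone
Product: 2 (S)-carvotanacetone, (5S)-2-methyl-5-(propan-2-yl)cyclohex-2-en-1-one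
Conditions: H2 (1 atm), RhCl(PPh3)3 (cat.), toluene, rt
Reagents that add atoms: none
Why: Homogeneous hydrogenation with RhCl(PPh3)3 is selective for the unhindered 1,1-disubstituted alkene over the conjugated trisubstituted one, so the isopropyl group is in place from the start and C14 keeps the carvone configuration.

Step 2
Reactants: 2 (S)-carvotanacetone
Product: 3 6-allyl-5-isopropyl-2-methylcyclohex-2-en-1-one, allyl trans to isopropyl
Conditions: LiN(iPr)2, THF, −78 °C; allyl bromide, DMPU, −78 → 0 °C
Reagents that add atoms: allyl bromide, C=CCBr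
Why: Kinetic α′-deprotonation gives the cross-conjugated lithium enolate, and the enolate alkylation should take place on the face away from the neighbouring isopropyl group, which sets C1 trans to C14.

Step 3
Reactants: 3 trans-6-allyl enone
Product: 4 2,3-epoxy ketone, oxirane oxygen trans to isopropyl and cis to allyl
Conditions: 30% H2O2, NaOH (aq., cat.), MeOH, 0 °C
Reagents that add atoms: hydrogen peroxide, OO
Why: In this Weitz–Scheffer nucleophilic epoxidation hydroperoxide should add axially to the β-carbon anti to the isopropyl group, so the oxirane oxygen (the later C12 oxygen) comes out trans to isopropyl and cis to the allyl arm, while the isolated terminal alkene does not react with the nucleophilic oxidant.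

Step 4
Reactants: 4 epoxy ketone
Product: 5 allylic alcohol, 4-allyl-5-isopropyl-2-methylcyclohex-2-en-1-ol (C12–OH cis to the allyl arm on C1, trans to isopropyl on C14)
Conditions: N2H4·H2O, AcOH (cat.), MeOH, 0 °C → rt, under N2
Reagents that add atoms: none
Why: Wharton transposition: the epoxy hydrazone collapses with loss of N2 to the allylic alcohol, the epoxide C–O bond at C12 staying intact, so the hydroxyl is cis to the C1 arm and the alkene lies at C10–C11.

Step 5
Reactants: 5 allylic alcohol
Product: 6 C12 p-methoxybenzyl (PMB) ether of 5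
Conditions: NaH, 4-MeOC6H4CH2Cl, Bu4NI (cat.), THF/DMF, 0 °C → rt
Reagents that add atoms: 4-methoxybenzyl chloride, COc1ccc(CCl)cc1
Why: Williamson etherification of the secondary allylic alkoxide; the PMB ether is chosen because it should outlast the borane, boron enolate, borohydride, silyl triflate and hydrogenation steps and then leave oxidatively beside silyl ethers.

Step 6
Reactants: 6 PMB ether
Product: 8 primary alcohol (C1 arm = 3-hydroxypropyl), via B-alkyl-9-BBN adduct 7 (not isolated)
Conditions: 9-BBN, THF, 0 °C → rt; then NaOH (aq.), 30% H2O2, 0 °C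
Reagents that add atoms: hydrogen peroxide, OO
Why: Brown hydroboration–oxidation: the bulky 9-BBN should add anti-Markovnikov to the monosubstituted alkene only and leave the trisubstituted ring alkene.

Step 7
Reactants: 8 primary alcohol
Product: 10 3-(cyclohexenyl)propanoic acid, via aldehyde 9 (not isolated)
Conditions: TEMPO (cat.), PhI(OAc)2, MeCN/H2O (1:1), rt
Reagents that add atoms: water, O
Why: Oxoammonium (TEMPO) oxidation with PhI(OAc)2 in aqueous acetonitrile should carry the primary alcohol through the aldehyde hydrate to the acid without touching the PMB ether or the alkene.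

Step 8
Reactants: 10 propanoic acid
Product: 12 N-acyl (R)-4-benzyloxazolidin-2-one, via mixed pivalic anhydride 11 (not isolated)
Conditions: t-BuCOCl, Et3N, THF, −20 °C; then (R)-4-benzyl-2-oxazolidinone, LiCl, −20 °C → rt
Reagents that add atoms: (R)-4-benzyl-2-oxazolidinone, O=C1N[C@H](Cc2ccccc2)CO1
Why: Acylation of the oxazolidinone through the mixed pivalic anhydride with LiCl and Et3N (attachment of the Evans auxiliary) needs no strong base; the (R)-auxiliary is chosen for the C3 configuration.

Step 9
Reactants: 13 (R)-lactic acid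
Product: 14 (2R,5R)-2-tert-butyl-5-methyl-1,3-dioxolan-4-one (cis)
Conditions: t-BuCHO, TsOH·H2O (cat.), H2SO4 (cat.), pentane, reflux (Dean–Stark); crystallisation from pentane/Et2O at −78 °C
Reagents that add atoms: pivalaldehyde, CC(C)(C)C=O
Why: Acid-catalysed acetalisation with removal of water (first stage of the Seebach self-regeneration of stereocentres) should give mainly the cis dioxolanone, in which the lactate centre induces the acetal centre; crystallisation removes the trans isomer.

Step 10
Reactants: 14 cis-dioxolanone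
Product: 15 5-(benzyloxymethyl)-2-tert-butyl-5-methyl-1,3-dioxolan-4-one, benzyloxymethyl trans to tert-butyl
Conditions: LiN(iPr)2, THF, −78 °C; BnOCH2Cl, −78 → −30 °C
Reagents that add atoms: benzyl chloromethyl ether, ClCOCc1ccccc1
Why: Seebach alkylation: the lithium enolate is attacked on the face opposite the tert-butyl group, so the benzyloxymethyl group takes the place of the original hydrogen and the quaternary C7 centre is set with overall retention.

Step 11
Reactants: 15 benzyloxymethyl dioxolanone
Product: 16 5-(hydroxymethyl) dioxolanone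
Conditions: H2 (1 atm), Pd/C (10%), EtOAc, rt
Reagents that add atoms: none
Why: Hydrogenolysis of the benzyl ether over Pd/C in a neutral solvent should leave the acid-sensitive acylal untouched.

Step 12
Reactants: 16 hydroxymethyl dioxolanone
Product: 17 5-formyl dioxolanone
Conditions: Dess–Martin periodinane, NaHCO3, CH2Cl2, 0 °C → rt
Reagents that add atoms: none
Why: Dess–Martin oxidation of the neopentyl-type primary alcohol gives an aldehyde with no α-hydrogen, so C7 cannot epimerise.

Step 13
Reactants: 17 formyl dioxolanone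
Product: 18 5-ethynyl dioxolanone
Conditions: Me3SiCHN2, LiN(iPr)2, THF, −78 °C; then 17, −78 °C → rt
Reagents that add atoms: (trimethylsilyl)diazomethane, C[Si](C)(C)C=[N+]=[N-]
Why: Colvin rearrangement: lithiated trimethylsilyldiazomethane should add to the aldehyde well before the lactone carbonyl at −78 °C, and loss of Me3SiOLi and N2 gives an alkylidene carbene that rearranges by 1,2-hydrogen shift to the terminal alkyne (C6≡C5).

Step 14
Reactants: 18 ethynyl dioxolanone
Product: 19 methyl (S)-2-hydroxy-2-methylbut-3-ynoate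
Conditions: NaOMe (cat.), MeOH, 0 °C
Reagents that add atoms: methanol, CO
Why: Methoxide-catalysed transesterification opens the acylal; the hemiacetal alkoxide expels pivalaldehyde and frees the tertiary alcohol, and C7 is not touched.

Step 15
Reactants: 19 hydroxy ester
Product: 20 methyl (S)-2-methyl-2-(triethylsilyloxy)but-3-ynoate
Conditions: Et3SiOTf, 2,6-lutidine, CH2Cl2, −78 → 0 °C
Reagents that add atoms: triethylsilyl trifluoromethanesulfonate, CC[Si](CC)(CC)OS(=O)(=O)C(F)(F)F
Why: Silylation of the hindered tertiary alcohol needs the silyl triflate; the TES ether is expected to survive to the end and is removed with HF.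

Step 16
Reactants: 20 TES-protected alkyne ester
Product: 21 methyl (S)-2-methyl-5-oxo-2-(triethylsilyloxy)pent-3-ynoate (C4–C8 ynal)
Conditions: LiN(iPr)2, THF, −78 °C; DMF, −78 → 0 °C; inverse quench into aq. KH2PO4
Reagents that add atoms: N,N-dimethylformamide, CN(C)C=O
Why: Formylation of a lithium acetylide with DMF: the ester has no α-hydrogen and is shielded by the quaternary centre, and the inverse buffered quench keeps dimethylamine from adding to the ynal.

Step 17
Reactants: 12 N-acyl oxazolidinone; 21 ynal
Product: 22 syn-aldol adduct (C3 bearing the imide carbonyl C15, C4–OH, C5≡C6, C7(Me)(OTES), C8 methyl ester)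
Conditions: 12, Bu2BOTf, i-Pr2NEt, CH2Cl2, −78 → 0 °C; then 21, −78 → −20 °C; pH 7 buffer, MeOH, 30% H2O2, 0 °C
Reagents that add atoms: none
Why: Evans syn-aldol reaction: the dibutylboron Z-enolate should react through a Zimmerman–Traxler chair on the face away from the benzyl group of the (R)-auxiliary, which sets C3 as the target needs and the C4 carbinol syn to it; alkynals are good acceptors and the hindered ester stays.

Step 18
Reactants: 22 aldol adduct
Product: 23 C15,C4-diol
Conditions: LiBH4, MeOH (1 equiv), THF, 0 °C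
Reagents that add atoms: none
Why: Reductive cleavage of the auxiliary with LiBH4: the imide carbonyl is much more electrophilic than the neopentyl-type methyl ester, so only C15 should be reduced, to the primary alcohol, and the auxiliary is recovered.

Step 19
Reactants: 23 diol
Product: 24 C15,C4-bis(tert-butyldimethylsilyl) ether
Conditions: t-BuMe2SiOTf, 2,6-lutidine, CH2Cl2, −78 → 0 °C
Reagents that add atoms: tert-butyldimethylsilyl trifluoromethanesulfonate, CC(C)(C)[Si](C)(C)OS(=O)(=O)C(F)(F)F
Why: Silylation with the triflate and 2,6-lutidine protects both hydroxyls in one operation and gives a primary and a secondary TBS ether that can later be told apart.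

Step 20
Reactants: 24 alkyne
Product: 25 (Z)-C5=C6 alkene
Conditions: H2 (1 atm), Pd/CaCO3 poisoned with Pb(OAc)2, quinoline, EtOAc, rt
Reagents that add atoms: none
Why: Lindlar-type semihydrogenation: syn addition of one H2 to the alkyne on poisoned palladium should give the Z alkene C5=C6 that the later hemiketal closure needs, without hydrogenolysis of the PMB ether or reduction of the trisubstituted alkene.

Step 21
Reactants: 25 Z-alkene PMB ether
Product: 26 C12 alcohol (hydroxy methyl ester)
Conditions: DDQ, CH2Cl2/pH 7 phosphate buffer (10:1), 0 °C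
Reagents that add atoms: none
Why: Oxidative PMB cleavage: DDQ abstracts hydride from the electron-rich benzyl ether and the hemiacetal hydrolyses, which frees only the C12 hydroxyl and leaves the silyl ethers and the alkenes.

Step 22
Reactants: 26 hydroxy methyl ester
Product: 27 seco acid (C8 carboxylic acid, C12–OH)
Conditions: KOSiMe3, THF, rt; then aq. KH2PO4
Reagents that add atoms: potassium trimethylsilanolate, C[Si](C)(C)[O-].[K+]
Why: Silanolate cleavage of a hindered methyl ester under non-aqueous conditions (acyl–oxygen cleavage, then desilylation of the silyl ester by the methoxide released); the silyl ethers should survive and no stereocentre is at risk because C7 is quaternary.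

Step 23
Reactants: 27 seco acid
Product: 29 twelve-membered lactone (C8 acyl on O12), via mixed trichlorobenzoic anhydride 28 (not isolated)
Conditions: 2,4,6-Cl3C6H2COCl, Et3N, THF, rt; then syringe-pump addition to DMAP, toluene, 80 °C (about 1 mM)
Reagents that add atoms: none
Why: Yamaguchi macrolactonisation: the mixed anhydride is opened by DMAP and the acylpyridinium is trapped by the C12 hydroxyl at high dilution, with retention at C12 since its C–O bond is not broken; the Z alkene and the cis relation of O12 and the C1 arm on the cyclohexene should bring the ends together.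

Step 24
Reactants: 29 twelve-membered lactone
Product: 30 twelve-membered 2-methylene oxacycle (cyclic allyl vinyl ether C9=C8–O–C12–C11=C10)
Conditions: Cp2TiMe2, toluene, 70 °C, dark; filtration through basic Al2O3
Reagents that add atoms: dimethyltitanocene, C[Ti](C)(C1C=CC=C1)C1C=CC=C1
Why: Petasis methylenation: thermally generated Cp2Ti=CH2 adds to the lactone carbonyl in a [2+2] cycloaddition and cycloreverts to the enol ether; the reagent is not basic, the carbonyl has no α-hydrogen, and silyl ethers and alkenes are tolerated.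

Step 25
Reactants: 30 twelve-membered 2-methylene oxacycle
Product: 31 ten-membered C8 ketone cis-fused to the cyclohexene (C11=C12)
Conditions: degassed xylene, i-Pr2NEt (trace), base-washed sealed tube, 150 °C
Reagents that add atoms: none
Why: Heating the cyclic allyl vinyl ether should bring about a concerted [3,3]-sigmatropic (Claisen) shift in which the methylene carbon C9 bonds to C10 while the C12–O bond breaks, the alkene moves to C11–C12 and C8 becomes a ketone. The closest known reaction type is the thermal Claisen ring contraction of 2-methylene oxacycles made by titanium methylenation of macrolactones. The ten-membered carbocycle C1–C10 closes by this sigmatropic ring contraction of the twelve-membered oxacycle through the six-membered, chair-like array C9–C8–O–C12–C11–C10, with O, C12 and C11 leaving the large ring and staying in the cyclohexene. The single new stereocentre C10 is controlled by C12: the shift is suprafacial across the cyclohexene, so C9 arrives on the face that carried the oxygen, which is also the face of the C2 arm on C1, and the cis ring fusion follows whether the array is a chair or a boat because C9 is a methylene. The step needs the rearrangement to win over ionisation of the allylic C12–O bond and over hydrolysis or isomerisation of the enol ether; acid-free conditions (base-washed glass, hindered amine), the absence of any other allyl vinyl ether or 1,5-diene, and the C2–C7 tether that holds the vinyl ether over the only reachable allyl terminus, C10, should secure this.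

Step 26
Reactants: 31 C8 ketone
Product: 32 (8S)-C8 alcohol, C8–OH trans to C7–O
Conditions: (R)-2-methyl-CBS-oxazaborolidine, catecholborane, toluene, −78 → −40 °C
Reagents that add atoms: none
Why: Corey–Bakshi–Shibata reduction under reagent control: with the quaternary C7 as the large and C9H2 as the small substituent the (R)-catalyst should deliver hydride to give the (8S)-alcohol, the face also favoured by a polar Felkin–Anh arrangement with the C7–O bond anti to the hydride; catecholborane at low temperature should not hydroborate the alkenes.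

Step 27
Reactants: 33 urocanic acid
Product: 34 methyl (E)-3-(1-methyl-1H-imidazol-4-yl)prop-2-enoate
Conditions: MeI (2.2 equiv), K2CO3, DMF, rt
Reagents that add atoms: iodomethane, CI
Why: Alkylation with iodomethane esterifies the carboxylate and methylates the imidazole; N-alkylation should occur mainly at the nitrogen remote from the acrylate substituent (the 1,4-isomer), and the minor 1,5-isomer should be removable by crystallisation.

Step 28
Reactants: 34 methyl N-methylurocanate
Product: 35 (E)-3-(1-methyl-1H-imidazol-4-yl)prop-2-enoic acid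
Conditions: LiOH, THF/H2O, rt; then HCl to pH 5
Reagents that add atoms: lithium hydroxide, [Li+].[OH-]
Why: Saponification of the methyl ester; the E alkene and the N-methylimidazole are stable to aqueous hydroxide.

Step 29
Reactants: 32 C8 alcohol; 35 N-methylurocanic acid
Product: 37 C8 (E)-N-methylurocanate, via mixed anhydride 36 (not isolated)
Conditions: 35, 2,4,6-Cl3C6H2COCl, Et3N, THF, rt; then 32, DMAP, toluene, 60 °C
Reagents that add atoms: none
Why: Yamaguchi esterification: the mixed anhydride and DMAP should acylate the hindered secondary C8 hydroxyl, the only free hydroxyl in the molecule, with retention at C8.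

Step 30
Reactants: 37 C8 urocanate
Product: 38 C15 primary alcohol (C4–OTBS and C7–OTES kept)
Conditions: HF·pyridine, pyridine, THF, 0 °C
Reagents that add atoms: none
Why: Selective desilylation: buffered HF·pyridine at 0 °C should cleave the primary TBS ether well before the hindered secondary allylic TBS and tertiary TES ethers.

Step 31
Reactants: 38 C15 alcohol
Product: 40 C3 carboxylic acid, via aldehyde 39 (not isolated)
Conditions: TEMPO (cat.), PhI(OAc)2, MeCN/pH 7 buffer (1:1), rt
Reagents that add atoms: water, O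
Why: TEMPO/PhI(OAc)2 oxidation in buffered aqueous acetonitrile takes the primary alcohol to the acid; the short-lived aldehyde is hydrated and oxidised on, which limits epimerisation at C3.

Step 32
Reactants: 40 C3 carboxylic acid
Product: 41 C3 methyl ester
Conditions: Me3SiCHN2, MeOH/toluene (1:4), 0 °C
Reagents that add atoms: (trimethylsilyl)diazomethane, C[Si](C)(C)C=[N+]=[N-]
Why: Esterification with trimethylsilyldiazomethane in methanol is neutral and fast and should not disturb C3 or the silyl ethers.

Step 33
Reactants: 41 methyl ester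
Product: 42 C4,C7-diol
Conditions: HF·pyridine (excess), pyridine, THF, 0 °C → rt
Reagents that add atoms: none
Why: Global desilylation with buffered HF·pyridine is non-basic, so the β-hydroxy ester should neither eliminate nor undergo retro-aldol cleavage and the urocanate stays.

Step 34
Reactants: 42 diol
Product: 44 target CNP0113846.1, via open-chain Z-enone 43 (not isolated)
Conditions: MnO2 (activated), CH2Cl2, rt
Reagents that add atoms: none
Why: Allylic oxidation with MnO2 is selective for the secondary allylic C4 hydroxyl; the Z-enone should be trapped at once by the C7 hydroxyl as the five-membered hemiketal (addition to the carbonyl), whose C4 configuration is fixed by the oxygen bridge, and this takes the ketone out of the β-keto ester before C3 can equilibrate.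

**Compound list**

1 | (S)-(+)-carvone | CC1=CC[C@@H](CC1=O)C(C)=C | starting material
2 | (S)-carvotanacetone, (5S)-2-methyl-5-(propan-2-yl)cyclohex-2-en-1-one | CC1=CC[C@@H](CC1=O)C(C)C | intermediate
3 | 6-allyl-5-isopropyl-2-methylcyclohex-2-en-1-one, allyl trans to isopropyl | CC1=CC[C@H](C(C)C)[C@@H](CC=C)C1=O | intermediate
4 | 2,3-epoxide of 3, oxirane oxygen trans to isopropyl, cis to allyl | C[C@]12O[C@H]1C[C@H](C(C)C)[C@@H](CC=C)C2=O | intermediate
5 | 4-allyl-5-isopropyl-2-methylcyclohex-2-en-1-ol, C12–OH cis to allyl, trans to isopropyl | CC1=C[C@H](CC=C)[C@@H](C(C)C)C[C@@H]1O | intermediate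
6 | C12 PMB ether of 5 | CC1=C[C@H](CC=C)[C@@H](C(C)C)C[C@@H]1OCc1ccc(OC)cc1 | intermediate
7 | B-alkyl-9-BBN adduct of 6 (boron on the terminal carbon of the arm; not isolated) | CC1=C[C@H](CCCB2C3CCCC2CCC3)[C@@H](C(C)C)C[C@@H]1OCc1ccc(OC)cc1 | intermediate
8 | primary alcohol, C1 arm = 3-hydroxypropyl | CC1=C[C@H](CCCO)[C@@H](C(C)C)C[C@@H]1OCc1ccc(OC)cc1 | intermediate
9 | aldehyde, C1 arm = 3-oxopropyl (not isolated) | CC1=C[C@H](CCC=O)[C@@H](C(C)C)C[C@@H]1OCc1ccc(OC)cc1 | intermediate
10 | propanoic acid, C1 arm = 2-carboxyethyl | CC1=C[C@H](CCC(=O)O)[C@@H](C(C)C)C[C@@H]1OCc1ccc(OC)cc1 | intermediate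
11 | mixed pivalic anhydride of 10 (not isolated) | CC1=C[C@H](CCC(=O)OC(=O)C(C)(C)C)[C@@H](C(C)C)C[C@@H]1OCc1ccc(OC)cc1 | intermediate
12 | N-acyl (R)-4-benzyloxazolidin-2-one of 10 | CC1=C[C@H](CCC(=O)N2[C@H](Cc3ccccc3)COC2=O)[C@@H](C(C)C)C[C@@H]1OCc1ccc(OC)cc1 | intermediate
13 | (R)-lactic acid | C[C@@H](O)C(O)=O | starting material
14 | (2R,5R)-2-tert-butyl-5-methyl-1,3-dioxolan-4-one (cis) | C[C@H]1O[C@@H](C(C)(C)C)OC1=O | intermediate
15 | 5-(benzyloxymethyl)-2-tert-butyl-5-methyl-1,3-dioxolan-4-one, benzyloxymethyl trans to tert-butyl | C[C@@]1(COCc2ccccc2)O[C@@H](C(C)(C)C)OC1=O | intermediate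
16 | 5-(hydroxymethyl) analogue of 15 | C[C@@]1(CO)O[C@@H](C(C)(C)C)OC1=O | intermediate
17 | 5-formyl analogue of 15 | C[C@@]1(C=O)O[C@@H](C(C)(C)C)OC1=O | intermediate
18 | 5-ethynyl analogue of 15 | C[C@@]1(C#C)O[C@@H](C(C)(C)C)OC1=O | intermediate
19 | methyl (S)-2-hydroxy-2-methylbut-3-ynoate | COC(=O)[C@@](C)(O)C#C | intermediate
20 | methyl (S)-2-methyl-2-(triethylsilyloxy)but-3-ynoate | COC(=O)[C@@](C)(O[Si](CC)(CC)CC)C#C | intermediate
21 | methyl (S)-2-methyl-5-oxo-2-(triethylsilyloxy)pent-3-ynoate | COC(=O)[C@@](C)(O[Si](CC)(CC)CC)C#CC=O | intermediate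
22 | Evans syn-aldol adduct (imide at C15, C4–OH syn to the C3 substituent, C5≡C6, C7–OTES, C8 methyl ester, C12–OPMB) | CC1=C[C@H](C[C@@H](C(=O)N2[C@H](Cc3ccccc3)COC2=O)[C@@H](O)C#C[C@](C)(O[Si](CC)(CC)CC)C(=O)OC)[C@@H](C(C)C)C[C@@H]1OCc1ccc(OC)cc1 | intermediate
23 | C15,C4-diol | CC1=C[C@H](C[C@@H](CO)[C@@H](O)C#C[C@](C)(O[Si](CC)(CC)CC)C(=O)OC)[C@@H](C(C)C)C[C@@H]1OCc1ccc(OC)cc1 | intermediate
24 | C15,C4-bis-TBS ether (alkyne) | CC1=C[C@H](C[C@@H](CO[Si](C)(C)C(C)(C)C)[C@@H](O[Si](C)(C)C(C)(C)C)C#C[C@](C)(O[Si](CC)(CC)CC)C(=O)OC)[C@@H](C(C)C)C[C@@H]1OCc1ccc(OC)cc1 | intermediate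
25 | (Z)-C5=C6 alkene | CC1=C[C@H](C[C@@H](CO[Si](C)(C)C(C)(C)C)[C@@H](O[Si](C)(C)C(C)(C)C)/C=C\[C@](C)(O[Si](CC)(CC)CC)C(=O)OC)[C@@H](C(C)C)C[C@@H]1OCc1ccc(OC)cc1 | intermediate
26 | C12 alcohol, C8 methyl ester | CC1=C[C@H](C[C@@H](CO[Si](C)(C)C(C)(C)C)[C@@H](O[Si](C)(C)C(C)(C)C)/C=C\[C@](C)(O[Si](CC)(CC)CC)C(=O)OC)[C@@H](C(C)C)C[C@@H]1O | intermediate
27 | seco acid (C8 acid, C12–OH) | CC1=C[C@H](C[C@@H](CO[Si](C)(C)C(C)(C)C)[C@@H](O[Si](C)(C)C(C)(C)C)/C=C\[C@](C)(O[Si](CC)(CC)CC)C(=O)O)[C@@H](C(C)C)C[C@@H]1O | intermediate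
28 | mixed 2,4,6-trichlorobenzoic anhydride of 27 (not isolated) | CC1=C[C@H](C[C@@H](CO[Si](C)(C)C(C)(C)C)[C@@H](O[Si](C)(C)C(C)(C)C)/C=C\[C@](C)(O[Si](CC)(CC)CC)C(=O)OC(=O)c2c(Cl)cc(Cl)cc2Cl)[C@@H](C(C)C)C[C@@H]1O | intermediate
29 | twelve-membered lactone (C8(=O)–O–C12; C15–OTBS, C4–OTBS, Z-C5=C6, C7–OTES) | O=C1O[C@H]2C[C@H](C(C)C)[C@H](C=C2C)C[C@@H](CO[Si](C)(C)C(C)(C)C)[C@@H](O[Si](C)(C)C(C)(C)C)/C=C\[C@]1(C)O[Si](CC)(CC)CC | intermediate
30 | twelve-membered 2-methylene oxacycle (cyclic allyl vinyl ether) | C=C1O[C@H]2C[C@H](C(C)C)[C@H](C=C2C)C[C@@H](CO[Si](C)(C)C(C)(C)C)[C@@H](O[Si](C)(C)C(C)(C)C)/C=C\[C@]1(C)O[Si](CC)(CC)CC | intermediate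
31 | ten-membered C8 ketone cis-fused to the cyclohexene | CC(C)(C)[Si](C)(C)OC[C@@H]1C[C@@H]2[C@@H](C(C)C)CC=C(C)[C@@H]2CC(=O)[C@@](C)(O[Si](CC)(CC)CC)/C=C\[C@@H]1O[Si](C)(C)C(C)(C)C | intermediate
32 | (8S)-C8 alcohol | CC(C)(C)[Si](C)(C)OC[C@@H]1C[C@@H]2[C@@H](C(C)C)CC=C(C)[C@@H]2C[C@H](O)[C@@](C)(O[Si](CC)(CC)CC)/C=C\[C@@H]1O[Si](C)(C)C(C)(C)C | intermediate
33 | urocanic acid | OC(=O)/C=C/c1c[nH]cn1 | starting material
34 | methyl (E)-3-(1-methyl-1H-imidazol-4-yl)prop-2-enoate | COC(=O)/C=C/c1cn(C)cn1 | intermediate
35 | (E)-3-(1-methyl-1H-imidazol-4-yl)prop-2-enoic acid | OC(=O)/C=C/c1cn(C)cn1 | intermediate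
36 | mixed 2,4,6-trichlorobenzoic anhydride of 35 (not isolated) | O=C(/C=C/c1cn(C)cn1)OC(=O)c1c(Cl)cc(Cl)cc1Cl | intermediate
37 | C8 (E)-N-methylurocanate (C15–OTBS, C4–OTBS, C7–OTES) | CC(C)(C)[Si](C)(C)OC[C@@H]1C[C@@H]2[C@@H](C(C)C)CC=C(C)[C@@H]2C[C@H](OC(=O)/C=C/c3cn(C)cn3)[C@@](C)(O[Si](CC)(CC)CC)/C=C\[C@@H]1O[Si](C)(C)C(C)(C)C | intermediate
38 | C15 primary alcohol | OC[C@@H]1C[C@@H]2[C@@H](C(C)C)CC=C(C)[C@@H]2C[C@H](OC(=O)/C=C/c3cn(C)cn3)[C@@](C)(O[Si](CC)(CC)CC)/C=C\[C@@H]1O[Si](C)(C)C(C)(C)C | intermediate
39 | C15 aldehyde (not isolated) | O=C[C@@H]1C[C@@H]2[C@@H](C(C)C)CC=C(C)[C@@H]2C[C@H](OC(=O)/C=C/c3cn(C)cn3)[C@@](C)(O[Si](CC)(CC)CC)/C=C\[C@@H]1O[Si](C)(C)C(C)(C)C | intermediate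
40 | C3 carboxylic acid | OC(=O)[C@@H]1C[C@@H]2[C@@H](C(C)C)CC=C(C)[C@@H]2C[C@H](OC(=O)/C=C/c3cn(C)cn3)[C@@](C)(O[Si](CC)(CC)CC)/C=C\[C@@H]1O[Si](C)(C)C(C)(C)C | intermediate
41 | C3 methyl ester | COC(=O)[C@@H]1C[C@@H]2[C@@H](C(C)C)CC=C(C)[C@@H]2C[C@H](OC(=O)/C=C/c3cn(C)cn3)[C@@](C)(O[Si](CC)(CC)CC)/C=C\[C@@H]1O[Si](C)(C)C(C)(C)C | intermediate
42 | C4,C7-diol | COC(=O)[C@@H]1C[C@@H]2[C@@H](C(C)C)CC=C(C)[C@@H]2C[C@H](OC(=O)/C=C/c3cn(C)cn3)[C@@](C)(O)/C=C\[C@@H]1O | intermediate
43 | open-chain Z-enone (C4 ketone, C7–OH; not isolated) | COC(=O)[C@@H]1C[C@@H]2[C@@H](C(C)C)CC=C(C)[C@@H]2C[C@H](OC(=O)/C=C/c3cn(C)cn3)[C@@](C)(O)/C=C\C1=O | intermediate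
44 | CNP0113846.1 | COC(=O)[C@@H]1C[C@@H]2[C@@H](C(C)C)CC=C(C)[C@@H]2C[C@H](OC(=O)/C=C/c2cn(C)cn2)[C@]2(C)C=C[C@@]1(O)O2 | target

**Count and risks**

Total: 34 steps. Longest linear sequence: 24 steps (steps 1–8, 17–26 and 29–34 from (S)-carvone; the branch from (R)-lactic acid through steps 9–16 is equally long).

Steps most likely to fail:

1. Step 25 (Claisen ring contraction). The bicyclic transition state may be reached only at temperatures at which the substrate no longer holds: ionisation of the allylic C12–O bond with elimination, or isomerisation of the exocyclic enol ether, could then outrun the [3,3] shift. Fallback, setting out from 30 and coming back at 31: the rearrangement is promoted by an organoaluminium Lewis acid at low temperature instead of by heat. Treatment of 30 with i-Bu3Al in CH2Cl2 at −78 → 0 °C should trigger the shift and reduce the ketone in the flask by β-hydride transfer, giving the ten-membered C8 carbinol (C8 epimer mixture) F1; oxidation of F1 with Dess–Martin periodinane returns ketone 31.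

2. Step 23 (macrolactonisation). Acyl transfer from the neopentyl-type, α-silyloxy acyl donor to the C12 hydroxyl may be so slow that intermolecular esterification to dimers and oligomers, or attack at the aryl carbonyl of the mixed anhydride, takes over. Fallback, setting out from 24 and coming back at 29: the ring is closed before the semihydrogenation, where the rod-like alkyne keeps the C4 substituents away from the acyl carbon. DDQ on 24 should give the alkynyl C12 alcohol F2, KOSiMe3 the alkynyl seco acid F3, activation with 2,4,6-trichlorobenzoyl chloride its mixed anhydride F4 (not isolated), and high-dilution cyclisation with DMAP the twelve-membered cycloalkyne lactone F5; semihydrogenation of F5 over Pd/CaCO3 poisoned with Pb(OAc)2 then gives 29.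

3. Step 34 (oxidation and hemiketal closure). While the open-chain β-keto ester exists, C3 may epimerise or the Z-enone may isomerise to the E form, which cannot close. Fallback, setting out from 37 and coming back at 44: C4 is oxidised and masked before the C3 carboxyl exists. Excess HF·pyridine on 37 should give the C15,C4,C7-triol F6; MnO2 oxidises only the allylic C4 hydroxyl, and the open-chain enone F7 (not isolated) closes to the hemiketal primary alcohol F8; TEMPO/PhI(OAc)2 takes F8 through the hemiketal aldehyde F9 (not isolated) to the hemiketal acid F10, which is esterified at once with Me3SiCHN2 in methanol to give 44.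

**Further compounds**

F1 | step 25 | ten-membered C8 carbinol, C8 epimer mixture (C8 left open in the SMILES) | CC(C)(C)[Si](C)(C)OC[C@@H]1C[C@@H]2[C@@H](C(C)C)CC=C(C)[C@@H]2CC(O)[C@@](C)(O[Si](CC)(CC)CC)/C=C\[C@@H]1O[Si](C)(C)C(C)(C)C
F2 | step 23 | alkynyl C12 alcohol, C8 methyl ester | CC1=C[C@H](C[C@@H](CO[Si](C)(C)C(C)(C)C)[C@@H](O[Si](C)(C)C(C)(C)C)C#C[C@](C)(O[Si](CC)(CC)CC)C(=O)OC)[C@@H](C(C)C)C[C@@H]1O
F3 | step 23 | alkynyl seco acid | CC1=C[C@H](C[C@@H](CO[Si](C)(C)C(C)(C)C)[C@@H](O[Si](C)(C)C(C)(C)C)C#C[C@](C)(O[Si](CC)(CC)CC)C(=O)O)[C@@H](C(C)C)C[C@@H]1O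
F4 | step 23 | mixed 2,4,6-trichlorobenzoic anhydride of F3 | CC1=C[C@H](C[C@@H](CO[Si](C)(C)C(C)(C)C)[C@@H](O[Si](C)(C)C(C)(C)C)C#C[C@](C)(O[Si](CC)(CC)CC)C(=O)OC(=O)c2c(Cl)cc(Cl)cc2Cl)[C@@H](C(C)C)C[C@@H]1O
F5 | step 23 | twelve-membered cycloalkyne lactone | O=C1O[C@H]2C[C@H](C(C)C)[C@H](C=C2C)C[C@@H](CO[Si](C)(C)C(C)(C)C)[C@@H](O[Si](C)(C)C(C)(C)C)C#C[C@]1(C)O[Si](CC)(CC)CC
F6 | step 34 | C15,C4,C7-triol of the C8 urocanate | OC[C@@H]1C[C@@H]2[C@@H](C(C)C)CC=C(C)[C@@H]2C[C@H](OC(=O)/C=C/c3cn(C)cn3)[C@@](C)(O)/C=C\[C@@H]1O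
F7 | step 34 | open-chain Z-enone with C15–OH | OC[C@@H]1C[C@@H]2[C@@H](C(C)C)CC=C(C)[C@@H]2C[C@H](OC(=O)/C=C/c3cn(C)cn3)[C@@](C)(O)/C=C\C1=O
F8 | step 34 | hemiketal primary alcohol (C15–OH) | OC[C@@H]1C[C@@H]2[C@@H](C(C)C)CC=C(C)[C@@H]2C[C@H](OC(=O)/C=C/c2cn(C)cn2)[C@]2(C)C=C[C@@]1(O)O2
F9 | step 34 | hemiketal aldehyde | O=C[C@@H]1C[C@@H]2[C@@H](C(C)C)CC=C(C)[C@@H]2C[C@H](OC(=O)/C=C/c2cn(C)cn2)[C@]2(C)C=C[C@@]1(O)O2
F10 | step 34 | hemiketal acid | OC(=O)[C@@H]1C[C@@H]2[C@@H](C(C)C)CC=C(C)[C@@H]2C[C@H](OC(=O)/C=C/c2cn(C)cn2)[C@]2(C)C=C[C@@]1(O)O2
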